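**Plan**

Ring letters: A = O-linked terminal ring, B = hub ring, C = inner ring of each arm, D = middle ring of each arm, E = C-linked terminal ring.

1. The retrosynthesis first removes fifteen O-methyl groups, then cuts four C–OH bonds: at C5 of ring A, at C5 of ring B (para to the C2 ether oxygen that holds ring A) and at C4 of each ring E. These are the only four ring carbons of the methylated skeleton with hydrogen on both neighbours; every other C–H is ortho to a methoxy, aryloxy or aryl group.
2. The tetra-deoxy skeleton is cut at both ring B–O–ring C ether bonds (hub dibromide plus two arm phenols). Each arm is cut at the ring C–O–ring D ether bond and the ring D–ring E biaryl bond, and the hub at the ring A–O–ring B ether bond.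
3. Forward order: Suzuki coupling (rings D–E), lithiation/oxidation to the ring D phenol, Ullmann coupling to ring C, debenzylation; Chan–Lam coupling (rings A–B); twofold Ullmann union; fourfold C–H hydroxylation; global demethylation. No ring is built; all eight benzene rings are purchased.
4. Stereochemistry: the target has no stereocentre, and the ring D–ring E axis is not stereogenic because ring E is symmetric about it.

Key step: step 8

Remark: all starting materials are taken to be catalogue compounds. Methyl is the only O-protecting group present when the iridium catalyst is used, because a benzyl group would offer unhindered aryl C–H bonds of its own.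

**Route**

Step 1
Reactants: 1 2-bromo-1,3,5-trimethoxybenzene; 2 2,6-dimethoxyphenylboronic acid (2 equiv)
Product: 3 2,2',4,6,6'-pentamethoxybiphenyl (rings D–E)
Conditions: Pd(OAc)2 (5 mol %), SPhos (10 mol %), K3PO4, toluene–H2O (10:1), 100 °C
Reagents that add atoms: none
Why: Suzuki–Miyaura coupling, in which the bulky electron-rich biarylphosphine SPhos gives a monoligated zerovalent palladium species that inserts into the hindered C–Br bond and is known to deliver tetra-ortho-substituted biaryls from 2,6-dialkoxyarylboronic acids, the excess of 2 covering protodeboronation.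

Step 2
Reactants: 3 2,2',4,6,6'-pentamethoxybiphenyl
Product: 6 3-(2,6-dimethoxyphenyl)-2,4,6-trimethoxyphenol, via aryllithium 4 (not isolated), via dimethyl arylboronate 5 (not isolated)
Conditions: n-BuLi (1.1 equiv), TMEDA, THF, 0 °C; B(OMe)3, −78 °C to rt; 30% aq H2O2, aq NaOH, 0 °C
Reagents that add atoms: hydrogen peroxide, OO (the phenol oxygen of 6); n-butyllithium, [Li]CCCC (lithium of 4 only); trimethyl borate, COB(OC)OC (boron and methoxy groups of 5 only)
Why: Directed ortho-metalation takes place at the ring D C–H flanked by two methoxy groups (both such positions are equivalent, while ring E has no C–H with two oxygen neighbours), and borate trapping followed by alkaline peroxide oxidation with 1,2-aryl shift from boron to oxygen is the standard aryllithium-to-phenol sequence.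

Step 3
Reactants: 7 4-bromo-2,6-dimethoxyphenol
Product: 8 2-(benzyloxy)-5-bromo-1,3-dimethoxybenzene (ring C unit)
Conditions: BnBr, K2CO3, DMF, rt
Reagents that add atoms: benzyl bromide, BrCc1ccccc1
Why: Williamson ether synthesis masks the ring C phenol so that its bromide can serve as the electrophile in the next step without self-coupling.

Step 4
Reactants: 6 3-(2,6-dimethoxyphenyl)-2,4,6-trimethoxyphenol; 8 2-(benzyloxy)-5-bromo-1,3-dimethoxybenzene
Product: 9 2-(benzyloxy)-5-[3-(2,6-dimethoxyphenyl)-2,4,6-trimethoxyphenoxy]-1,3-dimethoxybenzene (benzyl-protected arm C–D–E)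
Conditions: CuI (10 mol %), picolinic acid (20 mol %), K3PO4, DMSO, 100 °C, argon
Reagents that add atoms: none
Why: Ullmann-type diaryl ether synthesis, with the hindered partner placed as the nucleophile (the CuI–picolinic acid system is known to arylate 2,6-disubstituted phenols) and the bromide of 8 free of ortho substituents.

Step 5
Reactants: 9 benzyl-protected arm
Product: 10 4-[3-(2,6-dimethoxyphenyl)-2,4,6-trimethoxyphenoxy]-2,6-dimethoxyphenol (arm phenol)
Conditions: H2 (1 atm), Pd/C, EtOAc–MeOH, rt
Reagents that add atoms: none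
Why: Catalytic hydrogenolysis cleaves only the benzylic C–O bond, leaving aryl methyl ethers, the diaryl ether and the biaryl untouched.

Step 6
Reactants: 11 2,6-dibromophenol; 12 3-methoxyphenylboronic acid (2 equiv)
Product: 13 1,3-dibromo-2-(3-methoxyphenoxy)benzene (hub, rings A–B)
Conditions: Cu(OAc)2 (2 equiv), pyridine, 4 Å molecular sieves, CH2Cl2, dry air, rt
Reagents that add atoms: none
Why: Chan–Lam–Evans O-arylation with divalent copper runs at room temperature, is known to accept 2,6-dihalophenols and leaves both C–Br bonds intact for the next coupling.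

Step 7
Reactants: 13 1,3-dibromo-2-(3-methoxyphenoxy)benzene; 10 arm phenol (2.4 equiv)
Product: 14 tetra-deoxy pentadeca-O-methyl octamer, 2-(3-methoxyphenoxy)-1,3-bis{4-[3-(2,6-dimethoxyphenyl)-2,4,6-trimethoxyphenoxy]-2,6-dimethoxyphenoxy}benzene
Conditions: CuI (20 mol %), picolinic acid (40 mol %), K3PO4, DMSO, 110 °C, argon
Reagents that add atoms: none
Why: Twofold Ullmann-type etherification of the same kind as step 4, in which the monovalent copper phenoxide of the di-ortho-methoxy phenol attacks each C–Br bond that has only one ortho substituent, a combination within the known scope of this catalyst system.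

Step 8
Reactants: 14 tetra-deoxy pentadeca-O-methyl octamer
Product: 16 octamer tetraphenol (14 carrying OH at C5 of ring A, C5 of ring B and C4 of both rings E; the pentadeca-O-methyl ether of the target), via tetrakis(pinacol boronate) 15 (not isolated)
Conditions: [Ir(OMe)(cod)]2 (5 mol %), 4,4'-di-tert-butyl-2,2'-bipyridine (10 mol %), B2pin2 (6 equiv), THF, 80 °C; volatiles removed; then 30% aq H2O2, aq NaOH, THF, 0 °C to rt
Reagents that add atoms: hydrogen peroxide, OO (the four new oxygen atoms of 16); bis(pinacolato)diboron, CC1(C)OB(OC1(C)C)B1OC(C)(C)C(C)(C)O1 (the boronate groups of 15 only)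
Why: The trivalent iridium tris(boryl) complex formed from the precatalyst, the bipyridine and B2pin2 cleaves an arene C–H bond only where no ortho substituent hinders its approach, C–B reductive elimination releases the aryl boronate, and hydroperoxide then adds to boron and a 1,2-aryl shift from boron to oxygen followed by hydrolysis gives each phenol at the borylated carbon. The closest known reaction type is the one-pot iridium-catalysed C–H borylation/oxidation that turns 1,3-disubstituted and 1,2,3-trisubstituted benzenes into their 5-hydroxy derivatives, here run at four sites of one substrate. No ring is closed and no stereocentre is created. The selectivity needed is purely positional: in 14 only C5 of ring A, C5 of ring B and C4 of each ring E have hydrogen on both neighbours, whereas C2, C4 and C6 of ring A, C4 and C6 of ring B, both C–H of each ring C, the single C–H of each ring D and C3 and C5 of each ring E are all ortho to a methoxy, aryloxy or aryl group. Methyl ethers offer no competing aryl C–H bond, and excess B2pin2 with a generous catalyst loading is used because all four target rings are electron-rich and should borylate slowly. Alkaline H2O2 is chosen as oxidant because it attacks only boron and should leave the very electron-rich rings C and D alone.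

Step 9
Reactants: 16 octamer tetraphenol
Product: 17 CNP0227063.0 (nonadecahydroxy octamer)
Conditions: BBr3 (40 equiv), CH2Cl2, −78 °C to rt; then MeOH, 0 °C; degassed aqueous work-up under argon
Reagents that add atoms: none
Why: Lewis-acid ether cleavage, in which BBr3 binds each methoxy oxygen and bromide removes the methyl group by SN2 attack, while diaryl ether and biaryl bonds offer no sp3 carbon and should persist.

**Compound list**

1 | 2-bromo-1,3,5-trimethoxybenzene | COc1cc(OC)c(Br)c(OC)c1 | starting material
2 | 2,6-dimethoxyphenylboronic acid | COc1cccc(OC)c1B(O)O | starting material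
3 | 2,2',4,6,6'-pentamethoxybiphenyl | COc1cc(OC)c(-c2c(OC)cccc2OC)c(OC)c1 | intermediate
4 | 3-lithio-2,2',4,6,6'-pentamethoxybiphenyl (formed in the flask, step 2) | [Li]c1c(OC)cc(OC)c(-c2c(OC)cccc2OC)c1OC | intermediate
5 | dimethyl (2,2',4,6,6'-pentamethoxybiphenyl-3-yl)boronate (formed in the flask, step 2) | COB(OC)c1c(OC)cc(OC)c(-c2c(OC)cccc2OC)c1OC | intermediate
6 | 3-(2,6-dimethoxyphenyl)-2,4,6-trimethoxyphenol | COc1cc(OC)c(-c2c(OC)cccc2OC)c(OC)c1O | intermediate
7 | 4-bromo-2,6-dimethoxyphenol | COc1cc(Br)cc(OC)c1O | starting material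
8 | 2-(benzyloxy)-5-bromo-1,3-dimethoxybenzene | COc1cc(Br)cc(OC)c1OCc1ccccc1 | intermediate
9 | 2-(benzyloxy)-5-[3-(2,6-dimethoxyphenyl)-2,4,6-trimethoxyphenoxy]-1,3-dimethoxybenzene | COc1cc(Oc2c(OC)cc(OC)c(-c3c(OC)cccc3OC)c2OC)cc(OC)c1OCc1ccccc1 | intermediate
10 | 4-[3-(2,6-dimethoxyphenyl)-2,4,6-trimethoxyphenoxy]-2,6-dimethoxyphenol | COc1cc(Oc2c(OC)cc(OC)c(-c3c(OC)cccc3OC)c2OC)cc(OC)c1O | intermediate
11 | 2,6-dibromophenol | Oc1c(Br)cccc1Br | starting material
12 | 3-methoxyphenylboronic acid | COc1cccc(B(O)O)c1 | starting material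
13 | 1,3-dibromo-2-(3-methoxyphenoxy)benzene | COc1cccc(Oc2c(Br)cccc2Br)c1 | intermediate
14 | tetra-deoxy pentadeca-O-methyl octamer (ring A 3-methoxyphenyl, ring B without OH, rings E 2,6-dimethoxyphenyl) | COc1cccc(Oc2c(Oc3c(OC)cc(Oc4c(OC)cc(OC)c(-c5c(OC)cccc5OC)c4OC)cc3OC)cccc2Oc2c(OC)cc(Oc3c(OC)cc(OC)c(-c4c(OC)cccc4OC)c3OC)cc2OC)c1 | intermediate
15 | tetrakis(pinacol boronate) of 14 at C5 of ring A, C5 of ring B and C4 of both rings E (formed in the flask, step 8) | COc1cc(B6OC(C)(C)C(C)(C)O6)cc(Oc2c(Oc3c(OC)cc(Oc4c(OC)cc(OC)c(-c5c(OC)cc(B6OC(C)(C)C(C)(C)O6)cc5OC)c4OC)cc3OC)cc(B6OC(C)(C)C(C)(C)O6)cc2Oc2c(OC)cc(Oc3c(OC)cc(OC)c(-c4c(OC)cc(B6OC(C)(C)C(C)(C)O6)cc4OC)c3OC)cc2OC)c1 | intermediate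
16 | octamer tetraphenol (new OH on rings A, B and both E; all other oxygens methylated) | COc1cc(O)cc(Oc2c(Oc3c(OC)cc(Oc4c(OC)cc(OC)c(-c5c(OC)cc(O)cc5OC)c4OC)cc3OC)cc(O)cc2Oc2c(OC)cc(Oc3c(OC)cc(OC)c(-c4c(OC)cc(O)cc4OC)c3OC)cc2OC)c1 | intermediate
17 | CNP0227063.0 | Oc1cc(O)cc(Oc2c(Oc3c(O)cc(Oc4c(O)cc(O)c(-c5c(O)cc(O)cc5O)c4O)cc3O)cc(O)cc2Oc2c(O)cc(Oc3c(O)cc(O)c(-c4c(O)cc(O)cc4O)c3O)cc2O)c1 | target

**Count and risks**

Total steps: 9. Longest linear sequence: 7 steps (steps 1, 2, 4, 5, 7, 8, 9, from 1 to 17); steps 3 and 6 are side branches.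

Steps most likely to fail:

Step 7. After the first ether bond is made, the remaining C–Br bond of the hub sits beside two aryloxy groups. The second coupling with the di-ortho-methoxy phenoxide may therefore stall, and protodebromination or copper-mediated oxidation of the electron-rich phenol may take over. The fallback sets out from 10 and returns at 14, forming both hindered ether bonds by uncatalysed nucleophilic aromatic substitution. Compound 10 (2.2 equiv) and 2,6-difluorobenzaldehyde with K2CO3 in DMF at 100 °C should give 2,6-bis{4-[3-(2,6-dimethoxyphenyl)-2,4,6-trimethoxyphenoxy]-2,6-dimethoxyphenoxy}benzaldehyde F1. Baeyer–Villiger oxidation of the electron-rich aldehyde (mCPBA, NaHCO3, CH2Cl2, 0 °C) and cleavage of the aryl formate (aq NaOH, MeOH) should give the corresponding 2,6-bis(aryloxy)phenol F2. Ullmann coupling of F2 with 3-iodoanisole (CuI, picolinic acid, K3PO4, DMSO, 90 °C), now between a hindered phenol and an unhindered aryl iodide, would lead back to 14.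

Step 8. Borylation may stop short at one or more of the four slowly reacting electron-rich sites as the catalyst decays, or steric control may erode next to a methoxy group; either would give mixtures of tri- and tetra-ols that are hard to separate. The fallback sets out from 14 and returns at 16, and uses C–H silylation in place of borylation. Treatment with HSiMe(OSiMe3)2, [Ir(OMe)(cod)]2, 2,4,7-trimethyl-1,10-phenanthroline and cyclohexene as hydrogen acceptor in THF at 100 °C should place the bulkier silyl group at the same four unhindered carbons, giving the tetrakis[bis(trimethylsiloxy)methylsilyl] octamer F3. This compound is stable to chromatography, so incompletely silylated material can be separated and resubmitted. Tamao–Fleming-type oxidation (H2O2, KHCO3, n-Bu4NF, THF–MeOH) would then give 16.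

Step 9. Cleavage of fifteen methyl ethers may stop at partly methylated congeners, and the free polyphenol may be lost to air oxidation during purification. The fallback sets out from 16 and returns at 17, and separates purification from release. The crude product of the BBr3 treatment is acetylated directly (Ac2O, pyridine, DMAP, rt) to the nonadecaacetate F4, which can be purified on silica. Congeners that keep a methoxy group are removed there and returned to BBr3. Acid-catalysed methanolysis of F4 (HCl generated from AcCl in degassed MeOH, 40 °C, argon) should then release 17 with only volatile by-products.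

**Further compounds**

F1 | step 7 | 2,6-bis{4-[3-(2,6-dimethoxyphenyl)-2,4,6-trimethoxyphenoxy]-2,6-dimethoxyphenoxy}benzaldehyde | O=Cc1c(Oc2c(OC)cc(Oc3c(OC)cc(OC)c(-c4c(OC)cccc4OC)c3OC)cc2OC)cccc1Oc1c(OC)cc(Oc2c(OC)cc(OC)c(-c3c(OC)cccc3OC)c2OC)cc1OC
F2 | step 7 | 2,6-bis{4-[3-(2,6-dimethoxyphenyl)-2,4,6-trimethoxyphenoxy]-2,6-dimethoxyphenoxy}phenol | Oc1c(Oc2c(OC)cc(Oc3c(OC)cc(OC)c(-c4c(OC)cccc4OC)c3OC)cc2OC)cccc1Oc1c(OC)cc(Oc2c(OC)cc(OC)c(-c3c(OC)cccc3OC)c2OC)cc1OC
F3 | step 8 | tetrakis[bis(trimethylsiloxy)methylsilyl] derivative of 14 (silicon at C5 of ring A, C5 of ring B and C4 of both rings E) | COc1cc([Si](C)(O[Si](C)(C)C)O[Si](C)(C)C)cc(Oc2c(Oc3c(OC)cc(Oc4c(OC)cc(OC)c(-c5c(OC)cc([Si](C)(O[Si](C)(C)C)O[Si](C)(C)C)cc5OC)c4OC)cc3OC)cc([Si](C)(O[Si](C)(C)C)O[Si](C)(C)C)cc2Oc2c(OC)cc(Oc3c(OC)cc(OC)c(-c4c(OC)cc([Si](C)(O[Si](C)(C)C)O[Si](C)(C)C)cc4OC)c3OC)cc2OC)c1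
F4 | step 9 | nonadeca-O-acetate of 17 | CC(=O)Oc1cc(OC(C)=O)cc(Oc2c(Oc3c(OC(C)=O)cc(Oc4c(OC(C)=O)cc(OC(C)=O)c(-c5c(OC(C)=O)cc(OC(C)=O)cc5OC(C)=O)c4OC(C)=O)cc3OC(C)=O)cc(OC(C)=O)cc2Oc2c(OC(C)=O)cc(Oc3c(OC(C)=O)cc(OC(C)=O)c(-c4c(OC(C)=O)cc(OC(C)=O)cc4OC(C)=O)c3OC(C)=O)cc2OC(C)=O)c1
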